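A turnover, one target made per catalyst charged, is the unit to read this flask in, and you get a pace by dividing a rate by the catalyst charge. Here are the flasks, the readings and the questions.

| setting | winter | summer | autumn | noon | midnight |
|---|---|---|---|---|---|
| substrate | 0.500 M | 0.250 M | 1.50 M | 0.500 M | 0.500 M |
| coupling partner | 1.50 M | 1.25 M | 1.50 M | 1.50 M | 1.50 M |
| free catalyst | 0.0100 M | 0.0100 M | 0.0100 M | 0.00500 M | 0.0100 M |
| time |  |  |  |  | 98 min |

- winter run (time / min: [target] / M): 7.0: 0.054; 14: 0.119; 21: 0.170; 28: 0.210; 35: 0.240; 42: 0.244; 49: 0.266
- summer run (time / min: [target] / M): 7.0: 0.057; 14: 0.092; 21: 0.128; 28: 0.151; 35: 0.154; 42: 0.152; 49: 0.143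
- autumn run (time / min: [target] / M): 7.0: 0.026; 14: 0.062; 21: 0.100; 28: 0.127; 35: 0.130; 42: 0.128; 49: 0.161
- noon run (time / min: [target] / M): 7.0: 0.032; 14: 0.062; 21: 0.078; 28: 0.099; 35: 0.121; 42: 0.139; 49: 0.151

(standard deviation of a reading: 0.007 M)

- Overall: substrate + coupling partner -> target, with free catalyst as catalyst.
- Constant volume, constant temperature.
- Bound and free are read together.
- "The second partner" is coupling partner.
- An order is taken over about fifteen percent of the charge, up and down.

* order of the initial rate in [free catalyst], near the charge of the winter run, the rate being that where two percent of its substrate are target
* order of the initial rate in [coupling partner], near the charge of the winter run, the rate being that where two percent of its substrate are target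
* target in the midnight run at 98 min, as a share of the substrate charged

Take the winter reading 0.119 M at 14 min, and divide it by that time and by the catalyst charge 0.0100 M. That gives the turnover pace f, 0.850 min⁻¹, an average over that stretch, and now turn the settings one at a time.

Catalyst first. By hand, if each catalyst works at its own pace, cutting the charge cuts the rate and leaves f alone. The noon run, at 0.00500 M, reads 0.062 M at 14 min, a pace of 0.886 min⁻¹, so I reckon the order in catalyst at 0.941.

Substrate next. By hand, you would expect more substrate to speed a catalyst or leave it unchanged. But the autumn run, at 1.50 M, turns over at 0.443 min⁻¹ up to 14 min, slower than f.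

The coupling partner has no clean pair of runs, since the summer run changes substrate too. If you let substrate count for nothing near the winter charge, the summer reading 0.092 M at 14 min gives an order of 1.41, a weak reading of my own.

Last comes time. The winter charge allows N, substrate over catalyst, or 50.0 turnovers, and at pace f you would reach them in 58.8 min. At 49 min pace f would give 41.6 turnovers, yet the winter reading counts 26.6, fewer, so the pace does not hold. The midnight run repeats the winter charge, so I would stay near that count, 53.2% of the substrate. The summer run's fall of 0.0110 M between 35 min and 49 min, against a scatter of 0.007 M, warns that this may be high.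

The forecast differs from me on the outcome: 0.9 in catalyst, 0.8 in coupling partner and 64% for the midnight run, on the view that “It looks like catalyst death with a lifetime of about 30 min”.

The midnight run gives 42.3% at 98 min, 22 percentage points under the forecast, with orders 1.0 in catalyst and 0.66 in coupling partner.

    free catalyst + substrate → catalyst-substrate complex (6.180 M⁻¹ min⁻¹)
    catalyst-substrate complex + coupling partner → target + free catalyst (6.180 M⁻¹ min⁻¹)
    target + coupling partner → side product (0.01446 M⁻¹ min⁻¹)
    catalyst-substrate complex + substrate ⇌ doubly bound catalyst, settled at all times (10.80 M⁻¹)

In this scheme target reacts with coupling partner to side product, at 0.0217 min⁻¹ per target with the partner at its charge. Pace f over 98 min would give 83.3 turnovers, yet the midnight run stands at 21.1 of its 50.0, below the winter count. The summer run counts the same way: its own pace up to 14 min, held over 49 min, would give 32.2 turnovers, its charge allows 25.0, and its reading at 49 min stands at 14.3.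

The runs were generated by integration with constants of no real substance; noise was put on by code.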